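**Strategy.** Kukoamine A is C2-symmetric about the middle of its spermine chain (4,9-diazadodecane numbering), so the disconnection cuts both the C3–N4 and N9–C10 bonds at the secondary amines N4 and N9. That leaves the C5–C8 diamine putrescine and two identical three-carbon aldehydes whose terminal nitrogens (N1, N12) already carry the dihydrocaffeoyl amide, with the catechol rings masked as benzyl ethers. One two-directional imine formation and hydride reduction should forge both C–N bonds and complete the acyclic spermine backbone without amine protection; no ring is formed and the two arene rings are spectators. The precursor is a 3-amidopropanal, released from its storable diethyl acetal just before use. Global hydrogenolysis ends the route.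

Key step: step 4

Assumption: the target is taken as the neutral free base drawn; after step 5 it is handled as its acetate salt and set free (weakly basic resin, argon) only when needed, because catechols oxidise in basic, aerated solution.

Step 1
Reactants: 1 3-(3,4-dihydroxyphenyl)propanoic acid (1.0 equiv); 2 benzyl bromide (3.3 equiv)
Product: 4 3-[3,4-bis(benzyloxy)phenyl]propanoic acid, via benzyl ester 3 (not isolated)
Conditions: K2CO3 (4 equiv), acetone, reflux, N2; filter, evaporate; then 2 M aq. NaOH, MeOH/THF, 60 °C; aq. HCl to pH 2
Reagents that add atoms: benzyl bromide (further equivalents of 2), BrCc1ccccc1; sodium hydroxide, [Na+].[OH-]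
Why: Williamson O-alkylation (SN2 on benzyl bromide) of the two phenoxides and the carboxylate consumes three equivalents of 2 and should give the tribenzyl compound 3, and saponification (acyl-oxygen ester hydrolysis) then frees the acid with loss of the ester benzyl group as benzyl alcohol, while the two aryl benzyl ethers, inert to hydroxide, stay in place.

Step 2
Reactants: 4 3-[3,4-bis(benzyloxy)phenyl]propanoic acid; 5 3,3-diethoxypropan-1-amine
Product: 7 3-[3,4-bis(benzyloxy)phenyl]-N-(3,3-diethoxypropyl)propanamide, via acyl imidazolide 6 (not isolated)
Conditions: CDI (1.1 equiv), THF, rt until CO2 evolution stops; then 5 (1.1 equiv), rt; aq. NaHCO3 work-up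
Reagents that add atoms: none
Why: Amide coupling through the acyl imidazolide: CDI activates the acid with loss of CO2 and the unhindered primary amine of 5 displaces imidazole under neutral conditions, so the acid-labile diethyl acetal should survive untouched.

Step 3
Reactants: 7 3-[3,4-bis(benzyloxy)phenyl]-N-(3,3-diethoxypropyl)propanamide
Product: 8 3-[3,4-bis(benzyloxy)phenyl]-N-(3-oxopropyl)propanamide
Conditions: Amberlyst-15 (sulfonic acid resin), acetone/H2O, rt; filter, concentrate below 30 °C, use at once
Reagents that add atoms: water, O
Why: Acid-catalysed acetal hydrolysis via the oxocarbenium ion should unmask the aldehyde without touching amide or benzyl ethers, and filtering off the resin gives a neutral solution, so the elimination-prone β-amido aldehyde never meets base before it is used directly in step 4.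

Step 4
Reactants: 8 3-[3,4-bis(benzyloxy)phenyl]-N-(3-oxopropyl)propanamide (2.05 equiv); 9 putrescine (butane-1,4-diamine, 1.0 equiv)
Product: 11 tetra-O-benzyl kukoamine A, via bis-aldimine 10 (not isolated)
Conditions: MeOH/CH2Cl2, anhydrous Na2SO4, 0 °C to rt; then NaBH4, 0 °C
Reagents that add atoms: none
Why: Both primary amines of 9 should add to the formyl group of 8 and dehydrate to the bis-aldimine 10, whose two C=N carbons then accept hydride from NaBH4, creating the C3–N4 and N9–C10 bonds in one flask. The closest known reaction type is the stepwise (indirect) reductive amination used to extend polyamine chains with N-acyl or N-carbamoyl 3-aminopropanals. No ring is closed and no stereocentre is formed, so neither closure mode nor stereocontrol is at issue. The selectivity needed is one alkylation per nitrogen: it is secured by withholding hydride until both amines are locked as imines, which cannot condense with a second aldehyde, and by using only a marginal excess of 8, which NaBH4 converts into the inert alcohol. Chemoselectivity comes from the substrate itself, since the N1 and N12 nitrogens are already amides and therefore non-nucleophilic, and NaBH4 spares amides and benzyl ethers. Imine formation at 0 °C to room temperature under neutral conditions should keep imine–enamine tautomerisation, and with it β-elimination of the amide, to a minimum.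

Step 5
Reactants: 11 tetra-O-benzyl kukoamine A
Product: 12 kukoamine A [N1,N12-bis(dihydrocaffeoyl)spermine]
Conditions: H2 (1 atm), 10% Pd/C, MeOH/AcOH, rt; filter under argon, evaporate
Reagents that add atoms: none
Why: Catalytic hydrogenolysis of the four benzylic C–O bonds on Pd should release both catechols, AcOH keeping N4 and N9 protonated so that they neither poison the catalyst nor expose the catechols to base-promoted air oxidation, while amides and the saturated chain are inert.

**Compound list**

1 | 3-(3,4-dihydroxyphenyl)propanoic acid (dihydrocaffeic acid) | OC(=O)CCc1ccc(O)c(O)c1 | starting material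
2 | benzyl bromide | BrCc1ccccc1 | starting material
3 | benzyl 3-[3,4-bis(benzyloxy)phenyl]propanoate | O=C(CCc1ccc(OCc2ccccc2)c(OCc2ccccc2)c1)OCc1ccccc1 | intermediate
4 | 3-[3,4-bis(benzyloxy)phenyl]propanoic acid | OC(=O)CCc1ccc(OCc2ccccc2)c(OCc2ccccc2)c1 | intermediate
5 | 3,3-diethoxypropan-1-amine | CCOC(CCN)OCC | starting material
6 | 3-[3,4-bis(benzyloxy)phenyl]-1-(1H-imidazol-1-yl)propan-1-one (acyl imidazolide) | O=C(CCc1ccc(OCc2ccccc2)c(OCc2ccccc2)c1)n1ccnc1 | intermediate
7 | 3-[3,4-bis(benzyloxy)phenyl]-N-(3,3-diethoxypropyl)propanamide | CCOC(CCNC(=O)CCc1ccc(OCc2ccccc2)c(OCc2ccccc2)c1)OCC | intermediate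
8 | 3-[3,4-bis(benzyloxy)phenyl]-N-(3-oxopropyl)propanamide | O=CCCNC(=O)CCc1ccc(OCc2ccccc2)c(OCc2ccccc2)c1 | intermediate
9 | putrescine (butane-1,4-diamine) | NCCCCN | starting material
10 | bis-aldimine of putrescine with two molecules of 8 (N4=C3 and N9=C10 double bonds) | O=C(CCc1ccc(OCc2ccccc2)c(OCc2ccccc2)c1)NCCC=NCCCCN=CCCNC(=O)CCc1ccc(OCc2ccccc2)c(OCc2ccccc2)c1 | intermediate
11 | tetra-O-benzyl kukoamine A, N1,N12-bis{3-[3,4-bis(benzyloxy)phenyl]propanoyl}spermine | O=C(CCc1ccc(OCc2ccccc2)c(OCc2ccccc2)c1)NCCCNCCCCNCCCNC(=O)CCc1ccc(OCc2ccccc2)c(OCc2ccccc2)c1 | intermediate
12 | kukoamine A, N1,N12-bis[3-(3,4-dihydroxyphenyl)propanoyl]spermine | O=C(CCc1ccc(O)c(O)c1)NCCCNCCCCNCCCNC(=O)CCc1ccc(O)c(O)c1 | target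

**Step count.** Total: 5 steps. Longest linear sequence: 5 steps (1 → 4 → 7 → 8 → 11 → 12); putrescine 9 enters at step 4.

**Steps most likely to fail**

Step 4. The risks are a second alkylation at N4 or N9 if hydride is added before imine formation is complete, and tautomerisation of the aldimine to its enamine followed by β-elimination of the amide, which would shed an acyl arm. The fallback drops the aldehyde and builds the two amide bonds last. It sets out from acid 4, which with N-hydroxysuccinimide and DCC (CH2Cl2/THF, 0 °C to rt) should give the active ester 2,5-dioxopyrrolidin-1-yl 3-[3,4-bis(benzyloxy)phenyl]propanoate F1. Commercial spermine (NCCCNCCCCNCCCN) is then treated with two equivalents of the ester in CH2Cl2 at −20 °C to rt. The unhindered primary amines should acylate in preference to the secondary ones, a known chemoselective route to N1,N12-diacylspermines, and the sequence returns to the route at compound 11.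

Step 3. The risks are loss of the amide by β-elimination (release of acrolein) and self-condensation of the aldehyde during hydrolysis and concentration. The fallback reaches the aldehyde by oxidation under anhydrous conditions. It sets out from acid 4, activated with CDI as in step 2 to the acyl imidazolide 6, which should acylate 3-aminopropan-1-ol (NCCCO) at nitrogen to give the hydroxy amide 3-[3,4-bis(benzyloxy)phenyl]-N-(3-hydroxypropyl)propanamide F2. Oxidation of the primary alcohol with Dess–Martin periodinane (CH2Cl2, rt) returns to the route at compound 8.

Step 5. The risks are stalling of the hydrogenolysis through adsorption of the polyamine on the Pd surface, leaving partly benzylated material, and reductive N-alkylation by solvent-derived aldehyde. The fallback is a Lewis-acid debenzylation that needs no catalyst surface. It sets out from compound 11, which is treated with excess BCl3 and pentamethylbenzene as benzyl-cation scavenger (CH2Cl2, −78 °C to 0 °C, MeOH quench). The aryl benzyl ethers should cleave while amides and ammonium centres persist, returning at compound 12 as its hydrochloride; no new compound arises (F0).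

**Further compounds**

F1 | step 4 | 2,5-dioxopyrrolidin-1-yl 3-[3,4-bis(benzyloxy)phenyl]propanoate | O=C(CCc1ccc(OCc2ccccc2)c(OCc2ccccc2)c1)ON1C(=O)CCC1=O
F2 | step 3 | 3-[3,4-bis(benzyloxy)phenyl]-N-(3-hydroxypropyl)propanamide | OCCCNC(=O)CCc1ccc(OCc2ccccc2)c(OCc2ccccc2)c1
F0 | step 5 | none | none
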